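**Plan**

- Retrosynthesis: the methylene bridge is cut first (C7–CH2 and CH2–C3 of the pyranone, one carbon between two nucleophiles). Then C3–C2 and O1–C7a of the dihydrofuran (ring B) are cut together, which leaves an ortho-bromobenzylic chloride and 6-methyl-2-methylidenehept-5-enal.
- Enabling feature: on ring A the benzylic carbon C3 and the oxygen-bearing carbon C7a both sit on C3a, and C7a is para to the acetyl carbon C5. An ortho-bromobenzylzinc is therefore a 1,3-dipole equivalent (nucleophilic C3, electrophilic C7a) that can add across the C=O of the enal, whose carbonyl becomes C2–O1.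
- Forward: ring A is taken ready-made from a symmetric 4-bromo-2,6-dioxygenated acetophenone (acetyl position fixed by symmetry) and is formylated, protected and converted to the benzylic chloride. The enal comes from propargyl alcohol. A formal (3+2) annulation closes ring B, the MOM groups are removed, and the separately made pyranone (ring C) is joined last by a Mannich-type one-carbon coupling.
- Stereochemistry: the only stereocenter, C2 (R), is set in the annulation by ligand-controlled Re-face benzyl transfer to the aldehyde and is not touched afterwards.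

Key step: step 9

Remark: (+)-MIB is (2R)-3-exo-morpholinoisoborneol; its sense of induction in step 9 is assigned by analogy with dialkylzinc additions to aldehydes, and (−)-MIB would be used if the sense were opposite.

**Route**

Step 1
Reactants: 1 5-bromo-2-methylpent-2-ene; 2 prop-2-yn-1-ol
Product: 4 6-methyl-2-methylidenehept-5-en-1-ol, via Grignard reagent 3 (not isolated)
Conditions: Mg, THF, 25 °C; then 2 (0.45 equiv), CuI (10 mol %), THF, −10 to 25 °C; aq NH4Cl
Reagents that add atoms: none
Why: Copper-catalysed anti carbomagnesiation of a propargylic magnesium alkoxide (chelation puts magnesium on the terminal carbon and the alkyl group on C2), followed by protonation, is an established route to 2-substituted allylic alcohols, and no stereocenter is formed.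

Step 2
Reactants: 4 6-methyl-2-methylidenehept-5-en-1-ol
Product: 5 6-methyl-2-methylidenehept-5-enal
Conditions: TEMPO (10 mol %), PhI(OAc)2 (1.1 equiv), CH2Cl2, 25 °C
Reagents that add atoms: none
Why: Nitroxyl-catalysed oxidation with PhI(OAc)2 as co-oxidant should take the primary allylic alcohol to the aldehyde without over-oxidation or alkene migration.

Step 3
Reactants: 6 1-(4-bromo-2,6-difluorophenyl)ethanone
Product: 7 1-(4-bromo-2,6-dimethoxyphenyl)ethanone
Conditions: NaOMe (2.5 equiv), MeOH, 65 °C
Reagents that add atoms: sodium methoxide (C[O-].[Na+])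
Why: Twofold nucleophilic aromatic substitution (SNAr), because both fluorides are ortho to the acetyl group and are far better leaving groups than the para bromide, which is kept for the later C–O coupling.

Step 4
Reactants: 7 1-(4-bromo-2,6-dimethoxyphenyl)ethanone
Product: 8 1-(4-bromo-2,6-dihydroxyphenyl)ethanone
Conditions: BBr3 (3 equiv), CH2Cl2, −78 to 25 °C; then H2O
Reagents that add atoms: none
Why: Boron tribromide cleavage of aryl methyl ethers, helped here by chelation to the neighbouring ketone, should give the resorcinol without touching the aryl bromide.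

Step 5
Reactants: 8 1-(4-bromo-2,6-dihydroxyphenyl)ethanone
Product: 9 3-acetyl-6-bromo-2,4-dihydroxybenzaldehyde
Conditions: Cl2CHOMe (1.1 equiv), TiCl4 (3 equiv), CH2Cl2, 0 °C; then aq HCl
Reagents that add atoms: dichloromethyl methyl ether (COC(Cl)Cl); water (O)
Why: Rieche formylation ortho to a phenol, in which the two free ring positions are equivalent by symmetry so that only one monoformyl product can form, and the new formyl group deactivates the ring against a second attack.

Step 6
Reactants: 9 3-acetyl-6-bromo-2,4-dihydroxybenzaldehyde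
Product: 10 3-acetyl-6-bromo-2,4-bis(methoxymethoxy)benzaldehyde
Conditions: NaH (2.2 equiv), MOMCl (2.4 equiv), DMF, 0 to 25 °C
Reagents that add atoms: chloromethyl methyl ether (COCCl)
Why: Williamson etherification of the two sodium phenoxides, where deprotonation breaks the hydrogen bonds to the carbonyl groups that would slow alkylation under amine-base conditions.

Step 7
Reactants: 10 3-acetyl-6-bromo-2,4-bis(methoxymethoxy)benzaldehyde
Product: 11 1-[4-bromo-3-(hydroxymethyl)-2,6-bis(methoxymethoxy)phenyl]ethanone
Conditions: NaBH4 (0.5 equiv), MeOH–THF, −20 °C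
Reagents that add atoms: none
Why: Chemoselective borohydride reduction, since the aldehyde should react much faster than the aryl methyl ketone flanked by two ortho alkoxy groups.

Step 8
Reactants: 11 1-[4-bromo-3-(hydroxymethyl)-2,6-bis(methoxymethoxy)phenyl]ethanone
Product: 12 1-[4-bromo-3-(chloromethyl)-2,6-bis(methoxymethoxy)phenyl]ethanone
Conditions: PPh3, N-chlorosuccinimide, CH2Cl2, 0 °C
Reagents that add atoms: N-chlorosuccinimide (O=C1CCC(=O)N1Cl)
Why: Appel-type chlorination under neutral conditions (chlorophosphonium activation, then SN2 by chloride) should spare the acid-labile MOM ethers and the ketone.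

Step 9
Reactants: 12 1-[4-bromo-3-(chloromethyl)-2,6-bis(methoxymethoxy)phenyl]ethanone; 5 6-methyl-2-methylidenehept-5-enal
Product: 16 1-[(2R)-4,6-bis(methoxymethoxy)-2-(6-methylhepta-1,5-dien-2-yl)-2,3-dihydro-1-benzofuran-5-yl]ethanone, via benzylzinc chloride 13 (not isolated), via mixed diorganozinc 14 (not isolated), via zinc alkoxide 15 (not isolated)
Conditions: Zn dust, LiCl, THF, 25 °C; Me3SiCH2MgCl (1.0 equiv), −30 °C; N,N,N',N'-tetraethylethylenediamine, (+)-MIB (10 mol %), 5 (0.9 equiv), toluene, −10 °C; then CuI (10 mol %), 3,4,7,8-tetramethyl-1,10-phenanthroline (20 mol %), Cs2CO3 (2 equiv), 100 °C, same flask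
Reagents that add atoms: none
Why: Proposed new method: the ortho-bromobenzylzinc unit of 14 is a 1,3-dipole equivalent (nucleophilic C3, latent electrophilic C7a), so zinc amino-alkoxide-catalysed transfer of the benzyl group to the carbonyl carbon of 5 forms C3–C2, and the zinc alkoxide 15 is then O-arylated at C7a by monovalent copper (oxidative addition into C7a–Br, C–O reductive elimination), in all a formal (3+2) annulation onto C=O. The closest known reaction types are the amino alcohol-catalysed enantioselective addition of diorganozinc reagents to aldehydes (known for alkyl, aryl and alkenyl groups but not for benzyl groups) and the copper-catalysed intramolecular O-arylation of 2-(2-bromoaryl)ethanols to 2,3-dihydrobenzofurans. Ring B closes in the 5-exo mode by attack of O1 on C7a. The C2 stereocenter is set by the ligand: (+)-MIB should deliver the benzyl group to the Re face of the α-branched enal through the usual anti dinuclear zinc transition state, which corresponds to (2R), and the C–O coupling does not touch it. The step needs zinc insertion at the benzylic C–Cl and not at C7a–Br (benzylic chlorides insert far faster at 25 °C), 1,2- and not 1,4-addition with transfer of benzyl and not of Me3SiCH2 (no copper is present until 5 is consumed, the silylmethyl group is a dummy ligand, and both positions ortho to C3a are substituted so that attack through the ring cannot compete), and a fast oxidative addition at C7a, which the acetyl group para to it favours. Copper is chosen for the closure because zerovalent palladium could ionise the allylic aryl ether of the product and erode C2.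

Step 10
Reactants: 16 1-[(2R)-4,6-bis(methoxymethoxy)-2-(6-methylhepta-1,5-dien-2-yl)-2,3-dihydro-1-benzofuran-5-yl]ethanone
Product: 17 1-[(2R)-4,6-dihydroxy-2-(6-methylhepta-1,5-dien-2-yl)-2,3-dihydro-1-benzofuran-5-yl]ethanone
Conditions: 3 M HCl, MeOH, 40 °C
Reagents that add atoms: none
Why: Acid-catalysed acetal exchange (MOM cleavage) is fast for aryl MOM ethers ortho to a ketone, at an acidity that the trisubstituted alkene and the allylic aryl ether should tolerate, and C2 is not involved.

Step 11
Reactants: 18 pentan-3-one; 19 propanedioyl dichloride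
Product: 20 6-ethyl-4-hydroxy-5-methyl-2H-pyran-2-one
Conditions: CH2Cl2, 40 °C (HCl evolution)
Reagents that add atoms: none
Why: C-acylation of the ketone enol by malonyl dichloride followed by O-acylation (lactonisation) of the resulting 1,3-diketone enol is a known one-flask route to 4-hydroxy-2-pyranones, in which the α-carbon of the ketone becomes C5 and its carbonyl carbon C6.

Step 12
Reactants: 20 6-ethyl-4-hydroxy-5-methyl-2H-pyran-2-one; 17 1-[(2R)-4,6-dihydroxy-2-(6-methylhepta-1,5-dien-2-yl)-2,3-dihydro-1-benzofuran-5-yl]ethanone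
Product: 23 3-{[(2R)-5-acetyl-4,6-dihydroxy-2-(6-methylhepta-1,5-dien-2-yl)-2,3-dihydro-1-benzofuran-7-yl]methyl}-6-ethyl-4-hydroxy-5-methyl-2H-pyran-2-one, via Mannich base 21 (not isolated), via methylidene dione 22 (not isolated)
Conditions: 20, Eschenmoser's salt (1.0 equiv), MeCN, 25 °C; then 17, 70 °C
Reagents that add atoms: N,N-dimethylmethyleneiminium iodide (C=[N+](C)C.[I-])
Why: Mannich aminomethylation of the 4-hydroxypyranone at C3, thermal loss of dimethylamine to the methylidene dione and Friedel–Crafts-type conjugate addition of C7 of 17 (the only unsubstituted carbon of ring A) should give the methylene bridge, as is usual for methylene-bridged acylphloroglucinol–pyranone dimers, and C2 is untouched.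

**Compound list**

1 | 5-bromo-2-methylpent-2-ene | CC(C)=CCCBr | starting material
2 | prop-2-yn-1-ol | C#CCO | starting material
3 | (4-methylpent-3-en-1-yl)magnesium bromide | CC(C)=CCC[Mg]Br | intermediate
4 | 6-methyl-2-methylidenehept-5-en-1-ol | C=C(CO)CCC=C(C)C | intermediate
5 | 6-methyl-2-methylidenehept-5-enal | C=C(C=O)CCC=C(C)C | intermediate
6 | 1-(4-bromo-2,6-difluorophenyl)ethanone | CC(=O)c1c(F)cc(Br)cc1F | starting material
7 | 1-(4-bromo-2,6-dimethoxyphenyl)ethanone | CC(=O)c1c(OC)cc(Br)cc1OC | intermediate
8 | 1-(4-bromo-2,6-dihydroxyphenyl)ethanone | CC(=O)c1c(O)cc(Br)cc1O | intermediate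
9 | 3-acetyl-6-bromo-2,4-dihydroxybenzaldehyde | CC(=O)c1c(O)cc(Br)c(C=O)c1O | intermediate
10 | 3-acetyl-6-bromo-2,4-bis(methoxymethoxy)benzaldehyde | CC(=O)c1c(OCOC)cc(Br)c(C=O)c1OCOC | intermediate
11 | 1-[4-bromo-3-(hydroxymethyl)-2,6-bis(methoxymethoxy)phenyl]ethanone | CC(=O)c1c(OCOC)cc(Br)c(CO)c1OCOC | intermediate
12 | 1-[4-bromo-3-(chloromethyl)-2,6-bis(methoxymethoxy)phenyl]ethanone | CC(=O)c1c(OCOC)cc(Br)c(CCl)c1OCOC | intermediate
13 | {[3-acetyl-6-bromo-2,4-bis(methoxymethoxy)phenyl]methyl}zinc chloride | CC(=O)c1c(OCOC)cc(Br)c(C[Zn]Cl)c1OCOC | intermediate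
14 | {[3-acetyl-6-bromo-2,4-bis(methoxymethoxy)phenyl]methyl}[(trimethylsilyl)methyl]zinc | CC(=O)c1c(OCOC)cc(Br)c(C[Zn]C[Si](C)(C)C)c1OCOC | intermediate
15 | {[(2R)-1-[3-acetyl-6-bromo-2,4-bis(methoxymethoxy)phenyl]-7-methyl-3-methylideneoct-6-en-2-yl]oxy}[(trimethylsilyl)methyl]zinc | C=C(CCC=C(C)C)[C@H](O[Zn]C[Si](C)(C)C)Cc1c(Br)cc(OCOC)c(C(C)=O)c1OCOC | intermediate
16 | 1-[(2R)-4,6-bis(methoxymethoxy)-2-(6-methylhepta-1,5-dien-2-yl)-2,3-dihydro-1-benzofuran-5-yl]ethanone | C=C(CCC=C(C)C)[C@H]1Cc2c(OCOC)c(C(C)=O)c(OCOC)cc2O1 | intermediate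
17 | 1-[(2R)-4,6-dihydroxy-2-(6-methylhepta-1,5-dien-2-yl)-2,3-dihydro-1-benzofuran-5-yl]ethanone | C=C(CCC=C(C)C)[C@H]1Cc2c(O)c(C(C)=O)c(O)cc2O1 | intermediate
18 | pentan-3-one | CCC(=O)CC | starting material
19 | propanedioyl dichloride (malonyl dichloride) | O=C(Cl)CC(=O)Cl | starting material
20 | 6-ethyl-4-hydroxy-5-methyl-2H-pyran-2-one | CCc1oc(=O)cc(O)c1C | intermediate
21 | 3-[(dimethylamino)methyl]-6-ethyl-4-hydroxy-5-methyl-2H-pyran-2-one | CCc1oc(=O)c(CN(C)C)c(O)c1C | intermediate
22 | 6-ethyl-5-methyl-3-methylidene-2H-pyran-2,4(3H)-dione | CCC1=C(C)C(=O)C(=C)C(=O)O1 | intermediate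
23 | 3-{[(2R)-5-acetyl-4,6-dihydroxy-2-(6-methylhepta-1,5-dien-2-yl)-2,3-dihydro-1-benzofuran-7-yl]methyl}-6-ethyl-4-hydroxy-5-methyl-2H-pyran-2-one | C=C(CCC=C(C)C)[C@H]1Cc2c(O)c(C(C)=O)c(O)c(Cc3c(O)c(C)c(CC)oc3=O)c2O1 | target

**Step count and risks**

Total steps: 12. Longest linear sequence: 9 steps (steps 3 to 10, then step 12).

Steps most likely to fail:

1. Step 9. The benzyl transfer may run without ligand control (uncatalysed background addition, or inhibition of the catalyst by halide salts or by the chelating MOM and acetyl groups), and the C–O coupling may stall on the zinc-bound alkoxide. The fallback uses known chemistry only, sets out from 12 and comes back at 16. The benzylzinc chloride 13, made as in step 9, is added without ligand to 5 (THF, 25 °C) to give racemic 1-[4-bromo-3-(2-hydroxy-7-methyl-3-methylideneoct-6-en-1-yl)-2,6-bis(methoxymethoxy)phenyl]ethanone F1. Dess–Martin oxidation gives the enone 1-[3-acetyl-6-bromo-2,4-bis(methoxymethoxy)phenyl]-7-methyl-3-methylideneoct-6-en-2-one F2. Corey–Bakshi–Shibata reduction ((S)-Me-CBS oxazaborolidine, catecholborane, toluene, −78 °C) should give 1-{4-bromo-3-[(2R)-2-hydroxy-7-methyl-3-methylideneoct-6-en-1-yl]-2,6-bis(methoxymethoxy)phenyl}ethanone F3, with the alkenyl group as the large substituent and the doubly ortho-substituted aryl methyl ketone too hindered to compete. Copper-catalysed cyclisation of the isolated alcohol (CuI, 3,4,7,8-tetramethyl-1,10-phenanthroline, Cs2CO3, toluene, 100 °C) then gives 16.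

2. Step 12. The methylidene dione may be consumed by self-condensation with 20 before it meets 17, and 17 may be alkylated at oxygen or react with free iminium salt. The fallback exchanges the roles of the partners, sets out from 17 and comes back at 23. 17 is aminomethylated at C7 with Eschenmoser's salt (CH2Cl2, 25 °C) to give 1-[(2R)-7-[(dimethylamino)methyl]-4,6-dihydroxy-2-(6-methylhepta-1,5-dien-2-yl)-2,3-dihydro-1-benzofuran-5-yl]ethanone F4. Heating F4 with 20 (1,4-dioxane, 90 °C) should expel dimethylamine to give the ortho-quinone methide of ring A, which the pyranone traps at its C3 to give 23.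

3. Step 1. The carbomagnesiation may stop at the deprotonated alkyne or leak to the linear regioisomer, and the Grignard reagent may couple with its own bromide. The fallback builds the 2-methylidene unit by olefination, sets out from 1 and comes back at 4. 1 alkylates the sodium salt of triethyl phosphonoacetate (NaH, DMF, 60 °C) to give ethyl 2-(diethoxyphosphoryl)-6-methylhept-5-enoate F5. Horner–Wadsworth–Emmons olefination with aqueous formaldehyde (K2CO3, 25 °C) gives ethyl 6-methyl-2-methylidenehept-5-enoate F6, and reduction with i-Bu2AlH (CH2Cl2, −78 °C) gives 4.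

**Further compounds**

F1 | step 9 | 1-[4-bromo-3-(2-hydroxy-7-methyl-3-methylideneoct-6-en-1-yl)-2,6-bis(methoxymethoxy)phenyl]ethanone (racemic) | CC(=O)c1c(OCOC)cc(Br)c(CC(O)C(=C)CCC=C(C)C)c1OCOC
F2 | step 9 | 1-[3-acetyl-6-bromo-2,4-bis(methoxymethoxy)phenyl]-7-methyl-3-methylideneoct-6-en-2-one | CC(=O)c1c(OCOC)cc(Br)c(CC(=O)C(=C)CCC=C(C)C)c1OCOC
F3 | step 9 | 1-{4-bromo-3-[(2R)-2-hydroxy-7-methyl-3-methylideneoct-6-en-1-yl]-2,6-bis(methoxymethoxy)phenyl}ethanone | C=C(CCC=C(C)C)[C@H](O)Cc1c(Br)cc(OCOC)c(C(C)=O)c1OCOC
F4 | step 12 | 1-[(2R)-7-[(dimethylamino)methyl]-4,6-dihydroxy-2-(6-methylhepta-1,5-dien-2-yl)-2,3-dihydro-1-benzofuran-5-yl]ethanone | C=C(CCC=C(C)C)[C@H]1Cc2c(O)c(C(C)=O)c(O)c(CN(C)C)c2O1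
F5 | step 1 | ethyl 2-(diethoxyphosphoryl)-6-methylhept-5-enoate | CCOC(=O)C(CCC=C(C)C)P(=O)(OCC)OCC
F6 | step 1 | ethyl 6-methyl-2-methylidenehept-5-enoate | C=C(CCC=C(C)C)C(=O)OCC
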